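Compare the amounts first: L is the smaller charge in each earlier run, so turn each G reading from a fraction of the E charge into G per L charged, multiplying it by the ratio of the two charges, a plain ratio that assumes nothing yet about how many L one G takes.

| setting | epsilon | zeta | delta | west | south-west | north-west |
|---|---|---|---|---|---|---|
| E | 0.023 M | 0.034 M | 0.036 M | 0.020 M | 0.030 M | 0.050 M |
| L | 0.022 M | 0.022 M | 0.022 M | 0.0220 M | 0.0220 M | 0.0220 M |
| remark | run made earlier | run made earlier | run made earlier |  |  |  |
| time |  |  |  | 15 h | 15 h | 15 h |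

| run | time / h | G / % | E / % |
|---|---|---|---|
| epsilon | 3.00 | 5.0 | 38.7 |
| epsilon | 6.00 | 10.9 | 19.7 |
| epsilon | 10.0 | 17.8 | 10.3 |
| epsilon | 12.0 | 18.9 | 8.5 |
| epsilon | 15.0 | 21.4 | 8.0 |
| zeta | 1.33 | 1.2 | 65.0 |
| zeta | 2.50 | 2.4 | 44.8 |
| zeta | 4.00 | 5.4 | 30.0 |
| zeta | 8.00 | 12.1 | 13.7 |
| zeta | 15.0 | 14.4 | 9.9 |
| delta | 3.00 | 3.8 | 38.4 |
| delta | 6.00 | 9.4 | 19.7 |
| delta | 10.0 | 11.7 | 11.2 |
| delta | 12.0 | 12.8 | 9.9 |
| delta | 15.0 | 13.0 | 9.7 |

(readings scatter by 0.5 percentage points)

* [G] at the end for west, south-west, north-west, in this order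
* how the row runs (hardly changes / rises all the way / falls, then rises / falls all the way / rises, then falls)

- "hardly changes" means that all values lie within two and a half points (for a concentration: within two and a half percent of the largest)

Draw epsilon on this scale: it gains 13 percentage points between 3.00 h and 10.0 h, then 3.8 points up to 15.0 h, so it bends near 10.0 h and climbs more slowly afterwards. Set delta beside it: at 6.00 h delta reads 15.4% against 11.4% for epsilon, so the richer run starts ahead, but its G moves by 0.2 points over the last interval, less than the scatter, so read delta as level. The curves then cross between 12.0 h and 15.0 h, as far as the scatter lets one read it. Take the ends of epsilon, zeta and delta, 22.4%, 22.3% and 21.3%, and call their mean the L-yield at the end, 22.0%.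

Reckon the new flasks from it: the same L-yield means G at 24.2%, 16.1% and 9.67% of the E charge in west, south-west and north-west, or 0.00483 M in each, a row that hardly changes. The forecast parts from this reckoning: it gives 0.0045 M, 0.0049 M and 0.0042 M, a row that rises, then falls, because “still rising at 15 h, while the richest run has levelled off”.

The flasks give 0.00462 M, 0.00482 M and 0.00440 M, so the row rises, then falls, as the forecast said.

    E ⇌ J (K = 3.00, k = 0.230 h⁻¹)
    L + X → Z (k = 36.0 M⁻¹ h⁻¹)
    L + J ⇌ Q (K = 25.0 M⁻¹, k = 10.0 M⁻¹ h⁻¹)
    L + Q → G (k = 37.0 M⁻¹ h⁻¹)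
    E → X (k = 0.110 h⁻¹)
    X ⇌ D (K = 1.10, k = 0.190 h⁻¹)

As L-yields the row reads 21.0%, 21.9% and 20.0%. In west at 1.53 h, L passes with X into Z at 1.1 times the forward rate at which it joins J into Q, and at 15.0 h west holds more Z than G, 32.4% against 23.1% of the E charge. North-west at 150 h, with L, the limiting reagent, at 0% of its charge, holds G at 8.95% of the E charge, an L-yield of 20.3%, and since each G takes two L, one into Q and one from Q into G, that G holds 40.7% of the L charge.

The numbers in the tables are simulated from invented constants, noise included.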